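The route rests on cutting two bonds of the tetrahydrofuran (ring atoms O, C19, C20, C21, C22) at once: O–C19 and C17–C18. The ring oxygen on C19 and the carbonyl carbon C17 on C18 are anti, which is what anti addition to a Z C18=C19 alkene delivers. In one operation divalent palladium triggers attack of the C22 hydroxyl, CO becomes C17 and methanol releases the ester. This closes the ring and sets C18 and C19. The precursor is an open-chain (Z)-alkenyl tertiary alcohol carrying C20, C22 and a silylated C24 hydroxyl. An allenylzinc addition (C16) and a C13–C14 Stille coupling to a lactone-bearing alkenyl iodide complete the skeleton. Alkyne 4 serves both halves.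

Key step: step 10

Remark: atoms are numbered from the lactone carbonyl (C1) to the aldehyde carbon (C24); the SMILES defines a trans-4,5-disubstituted lactone (4S,5R), so C4 and C5 are set by an anti-selective crotylation.

Step 1
Reactants: 1 (S)-3-bromo-2-methylpropan-1-ol
Product: 2 (S)-(3-bromo-2-methylpropoxy)(tert-butyl)dimethylsilane
Conditions: TBSCl, imidazole, CH2Cl2, 0 °C to rt
Reagents that add atoms: tert-butyldimethylsilyl chloride, CC(C)(C)[Si](C)(C)Cl
Why: Routine silyl ether formation on a primary alcohol, which leaves untouched the purchased stereocentre that becomes C20 in one half and C10 in the other.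

Step 2
Reactants: 2 (S)-(3-bromo-2-methylpropoxy)(tert-butyl)dimethylsilane; 3 lithium acetylide–ethylenediamine complex
Product: 4 (R)-tert-butyldimethyl[(2-methylpent-4-yn-1-yl)oxy]silane
Conditions: DMSO, 0 °C to rt
Reagents that add atoms: none
Why: SN2 alkylation of an acetylide by a primary bromide in a dipolar aprotic solvent gives the terminal alkyne without touching the neighbouring stereocentre, and 4 is the branching point for both halves.

Step 3
Reactants: 4 (R)-tert-butyldimethyl[(2-methylpent-4-yn-1-yl)oxy]silane; 5 trimethylaluminium; 6 paraformaldehyde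
Product: 9 (R,E)-6-[(tert-butyldimethylsilyl)oxy]-3,5-dimethylhex-2-en-1-ol, via alkenyldimethylalane 7 (not isolated), via lithium alkenylalanate 8 (not isolated)
Conditions: Me3Al, Cp2ZrCl2 (25 mol %), CH2Cl2, 0 °C to rt; n-BuLi, THF, −78 °C; (CH2O)n, −78 °C to rt
Reagents that add atoms: none
Why: Zirconium-catalysed carboalumination adds methyl and aluminium syn with the metal at the terminus, and hydroxymethylation of the derived alanate proceeds with retention, so the E trisubstituted allylic alcohol (C22=C23) should result.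

Step 4
Reactants: 9 (R,E)-6-[(tert-butyldimethylsilyl)oxy]-3,5-dimethylhex-2-en-1-ol
Product: 10 {(2R,3R)-3-[(R)-3-((tert-butyldimethylsilyl)oxy)-2-methylpropyl]-3-methyloxiran-2-yl}methanol
Conditions: Ti(OiPr)4 (10 mol %), D-(−)-diethyl tartrate (12 mol %), t-BuOOH, 4 Å MS, CH2Cl2, −20 °C
Reagents that add atoms: tert-butyl hydroperoxide, CC(C)(C)OO
Why: Sharpless asymmetric epoxidation is reagent-controlled, and the D-(−)-tartrate catalyst should give the (2R,3R)-epoxide of this geraniol-type E allylic alcohol, which sets the C22–O bond.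

Step 5
Reactants: 10 {(2R,3R)-3-[(R)-3-((tert-butyldimethylsilyl)oxy)-2-methylpropyl]-3-methyloxiran-2-yl}methanol
Product: 11 (3R,5R)-6-[(tert-butyldimethylsilyl)oxy]-3,5-dimethylhexane-1,3-diol
Conditions: NaAlH2(OCH2CH2OMe)2, THF, 0 °C to rt
Reagents that add atoms: none
Why: Hydroxyl-directed hydride opening of a 2,3-epoxy alcohol occurs at the less substituted C23, giving the 1,3-diol with the C22–O bond and its configuration retained.

Step 6
Reactants: 11 (3R,5R)-6-[(tert-butyldimethylsilyl)oxy]-3,5-dimethylhexane-1,3-diol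
Product: 12 (3R,5R)-6-[(tert-butyldimethylsilyl)oxy]-1-[(tert-butyldiphenylsilyl)oxy]-3,5-dimethylhexan-3-ol
Conditions: TBDPSCl, imidazole, CH2Cl2, 0 °C
Reagents that add atoms: tert-butyldiphenylsilyl chloride, CC(C)(C)[Si](Cl)(c1ccccc1)c1ccccc1
Why: Silylation with a bulky chlorosilane distinguishes the primary C24 hydroxyl from the tertiary C22 hydroxyl, and TBDPS is chosen because it must outlast the acid of steps 7 and 10.

Step 7
Reactants: 12 (3R,5R)-6-[(tert-butyldimethylsilyl)oxy]-1-[(tert-butyldiphenylsilyl)oxy]-3,5-dimethylhexan-3-ol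
Product: 13 (2R,4R)-6-[(tert-butyldiphenylsilyl)oxy]-2,4-dimethylhexane-1,4-diol
Conditions: camphorsulfonic acid (10 mol %), MeOH/CH2Cl2, 0 °C
Reagents that add atoms: none
Why: Acid-catalysed methanolysis removes a primary TBS ether much faster than a TBDPS ether, a standard orthogonal desilylation.

Step 8
Reactants: 13 (2R,4R)-6-[(tert-butyldiphenylsilyl)oxy]-2,4-dimethylhexane-1,4-diol
Product: 15 (3R,5R)-5-{2-[(tert-butyldiphenylsilyl)oxy]ethyl}-3,5-dimethyltetrahydrofuran-2-ol (both anomers), via open hydroxy aldehyde 14 (not isolated)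
Conditions: IBX, DMSO, rt
Reagents that add atoms: none
Why: IBX oxidation of a 1,4-diol stops at the γ-lactol because the hydroxy aldehyde is trapped by the C22 hydroxyl, and the cyclic form also shields C20 from enolisation.

Step 9
Reactants: 15 (3R,5R)-5-{2-[(tert-butyldiphenylsilyl)oxy]ethyl}-3,5-dimethyltetrahydrofuran-2-ol; 16 ethyltriphenylphosphonium bromide
Product: 18 (3R,5R,6Z)-1-[(tert-butyldiphenylsilyl)oxy]-3,5-dimethyloct-6-en-3-ol, via ethylidenetriphenylphosphorane 17 (not isolated)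
Conditions: 16, KN(SiMe3)2, THF, 0 °C; then 15, −78 °C to rt
Reagents that add atoms: none
Why: Wittig olefination of the ring-opened lactol with a non-stabilised ylide under lithium-free conditions is kinetically Z-selective and at the same time releases the C22 tertiary hydroxyl.

Step 10
Reactants: 18 (3R,5R,6Z)-1-[(tert-butyldiphenylsilyl)oxy]-3,5-dimethyloct-6-en-3-ol; 19 carbon monoxide; 20 methanol
Product: 23 methyl (R)-2-[(2R,3R,5R)-5-{2-[(tert-butyldiphenylsilyl)oxy]ethyl}-3,5-dimethyltetrahydrofuran-2-yl]propanoate, via alkylpalladium chloride 21 (not isolated), via acylpalladium chloride 22 (not isolated)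
Conditions: PdCl2(MeCN)2 (10 mol %), CuCl2 (3 equiv), NaOAc (3 equiv), CO (1 atm), MeOH, rt
Reagents that add atoms: none
Why: Divalent palladium binds the Z C18=C19 alkene and the C22 hydroxyl adds to C19 from the opposite face (anti oxypalladation, 5-exo-trig, closing the ring O/C19/C20/C21/C22) to give 21, CO inserts into the C18–Pd bond with retention to give 22, methanol cleaves the acyl complex and CuCl2 returns zerovalent palladium to the divalent state. This is the Wacker-type intramolecular alkoxycarbonylation of hydroxyalkenes, a known reaction that is stereospecific for internal alkenes; a tertiary alcohol is only a less common nucleophile and profits from the gem-disubstitution at C22. C18 is fixed by that stereospecificity, since net anti addition of O and C17 to a Z alkene gives the (18R,19R) anti array. C19 is fixed by A(1,3) strain, which holds the C20–H bond in the alkene plane beside the C18 methyl group, so the C21 tether carries oxygen to one face and the C20 methyl group ends trans to the C18 side chain on the ring. The step needs this facial selectivity, 5-exo over 6-endo regioselectivity (secured by the tether length) and CO capture faster than β-hydride elimination (favoured by CO saturation and the chloride-rich medium). NaOAc takes up the HCl formed, so the TBDPS ether and the tertiary carbinol should survive.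

Step 11
Reactants: 23 methyl (R)-2-[(2R,3R,5R)-5-{2-[(tert-butyldiphenylsilyl)oxy]ethyl}-3,5-dimethyltetrahydrofuran-2-yl]propanoate
Product: 24 (S)-2-[(2R,3R,5R)-5-{2-[(tert-butyldiphenylsilyl)oxy]ethyl}-3,5-dimethyltetrahydrofuran-2-yl]propan-1-ol
Conditions: iBu2AlH, CH2Cl2, −78 to 0 °C
Reagents that add atoms: none
Why: Standard aluminium hydride reduction of an ester to the primary alcohol, to which the silyl ether, the ring and the four stereocentres are inert (the C18 descriptor changes by priority only).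

Step 12
Reactants: 24 (S)-2-[(2R,3R,5R)-5-{2-[(tert-butyldiphenylsilyl)oxy]ethyl}-3,5-dimethyltetrahydrofuran-2-yl]propan-1-ol
Product: 25 (R)-2-[(2R,3R,5R)-5-{2-[(tert-butyldiphenylsilyl)oxy]ethyl}-3,5-dimethyltetrahydrofuran-2-yl]propanal
Conditions: Dess–Martin periodinane, CH2Cl2, 0 °C to rt
Reagents that add atoms: none
Why: Dess–Martin oxidation is mild and non-basic, so the α-stereocentre C18 should survive, and the aldehyde is used at once.

Step 13
Reactants: 26 pent-3-yn-2-one
Product: 27 (S)-pent-3-yn-2-ol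
Conditions: Ru[(S,S)-TsDPEN](p-cymene) (preformed amido complex, 1 mol %), iPrOH, rt
Reagents that add atoms: none
Why: Noyori asymmetric transfer hydrogenation reduces alkynyl ketones only at the carbonyl group, and the (S,S)-catalyst places the alkynyl group like an aryl group and should give the S alcohol.

Step 14
Reactants: 27 (S)-pent-3-yn-2-ol
Product: 28 (S)-pent-3-yn-2-yl methanesulfonate
Conditions: MsCl, Et3N, CH2Cl2, −78 to 0 °C
Reagents that add atoms: methanesulfonyl chloride, CS(=O)(=O)Cl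
Why: Sulfonylation at oxygen leaves the carbinol configuration unchanged and supplies the leaving group for palladium.

Step 15
Reactants: 25 (R)-2-[(2R,3R,5R)-5-{2-[(tert-butyldiphenylsilyl)oxy]ethyl}-3,5-dimethyltetrahydrofuran-2-yl]propanal; 28 (S)-pent-3-yn-2-yl methanesulfonate
Product: 30 (2S,3R,4R)-2-[(2R,3R,5R)-5-{2-[(tert-butyldiphenylsilyl)oxy]ethyl}-3,5-dimethyltetrahydrofuran-2-yl]-4-methylhept-5-yn-3-ol, via allenylzinc 29 (not isolated)
Conditions: Pd(OAc)2 (5 mol %), PPh3 (5 mol %), Et2Zn (3 equiv), THF, −78 to −20 °C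
Reagents that add atoms: none
Why: Zerovalent palladium displaces the mesylate anti (SN2'), Et2Zn transmetalates to the chiral allenylzinc 29 and its cyclic SE2' addition transfers the mesylate chirality with overall inversion to C16 (R) and gives the anti C16/C17 pair (C17 is erased later), while the methyl-capped alkyne already carries the C14 methyl group.

Step 16
Reactants: 30 (2S,3R,4R)-2-[(2R,3R,5R)-5-{2-[(tert-butyldiphenylsilyl)oxy]ethyl}-3,5-dimethyltetrahydrofuran-2-yl]-4-methylhept-5-yn-3-ol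
Product: 31 (2S,3R,4R)-2-[(2R,3R,5R)-5-(2-hydroxyethyl)-3,5-dimethyltetrahydrofuran-2-yl]-4-methylhept-5-yn-3-ol
Conditions: Bu4NF, THF, rt
Reagents that add atoms: none
Why: Fluoride desilylation is placed here, before the base-sensitive lactone is present, so that both carbinols can be oxidised together at the end.

Step 17
Reactants: 31 (2S,3R,4R)-2-[(2R,3R,5R)-5-(2-hydroxyethyl)-3,5-dimethyltetrahydrofuran-2-yl]-4-methylhept-5-yn-3-ol
Product: 32 (2S,3R,4R,5E)-2-[(2R,3R,5R)-5-(2-hydroxyethyl)-3,5-dimethyltetrahydrofuran-2-yl]-4-methyl-6-(tributylstannyl)hept-5-en-3-ol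
Conditions: Bu3SnH, PdCl2(PPh3)2 (5 mol %), THF, 0 °C to rt
Reagents that add atoms: tributyltin hydride, CCCC[SnH](CCCC)CCCC
Why: Palladium-catalysed hydrostannation adds H and Sn syn, and tin should go to the methyl-bearing C14 because C15 is shielded by the branched C16, giving the E alkenylstannane.

Step 18
Reactants: 4 (R)-tert-butyldimethyl[(2-methylpent-4-yn-1-yl)oxy]silane
Product: 34 (R,E)-tert-butyl[(5-iodo-2-methylpent-4-en-1-yl)oxy]dimethylsilane, via alkenylzirconocene chloride 33 (not isolated)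
Conditions: Cp2ZrHCl, THF, rt; then I2, 0 °C
Reagents that add atoms: iodine, II
Why: Hydrozirconation places the metal syn at the terminal carbon and iodinolysis occurs with retention, giving the E alkenyl iodide (C12=C13).

Step 19
Reactants: 34 (R,E)-tert-butyl[(5-iodo-2-methylpent-4-en-1-yl)oxy]dimethylsilane
Product: 35 (R,E)-5-iodo-2-methylpent-4-en-1-ol
Conditions: camphorsulfonic acid (10 mol %), MeOH, 0 °C to rt
Reagents that add atoms: none
Why: Acid-catalysed methanolysis of a primary TBS ether, to which the alkenyl iodide is inert.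

Step 20
Reactants: 35 (R,E)-5-iodo-2-methylpent-4-en-1-ol
Product: 36 (R,E)-5-iodo-2-methylpent-4-enal
Conditions: Dess–Martin periodinane, CH2Cl2, 0 °C to rt
Reagents that add atoms: none
Why: Dess–Martin oxidation under non-basic conditions should keep the α-stereocentre C10 intact, and the aldehyde is used directly.

Step 21
Reactants: 37 methyl bis(2,2,2-trifluoroethyl)phosphonoacetate; 38 iodoethane
Product: 40 methyl 2-[bis(2,2,2-trifluoroethoxy)phosphoryl]butanoate (racemic), via sodium phosphonoacetate 39 (not isolated)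
Conditions: NaH, THF/DMF, 0 °C; then EtI, rt
Reagents that add atoms: none
Why: Malonate-type C-alkylation of the stabilised phosphonoacetate anion with a primary iodide installs the future C8 ethyl group.

Step 22
Reactants: 36 (R,E)-5-iodo-2-methylpent-4-enal; 40 methyl 2-[bis(2,2,2-trifluoroethoxy)phosphoryl]butanoate
Product: 42 methyl (2Z,4R,6E)-2-ethyl-7-iodo-4-methylhepta-2,6-dienoate, via potassium phosphonate 41 (not isolated)
Conditions: 40, KN(SiMe3)2, 18-crown-6, THF, −78 °C; then 36
Reagents that add atoms: none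
Why: In the Still–Gennari olefination the electron-poor phosphonate with a dissociated potassium ion eliminates from the kinetic adduct, which places C10 cis to the ester (Z C8=C9) without epimerising C10 at low temperature.

Step 23
Reactants: 42 methyl (2Z,4R,6E)-2-ethyl-7-iodo-4-methylhepta-2,6-dienoate
Product: 43 (2Z,4R,6E)-2-ethyl-7-iodo-4-methylhepta-2,6-dien-1-ol
Conditions: iBu2AlH, CH2Cl2, −78 °C
Reagents that add atoms: none
Why: 1,2-Reduction of an enoate with an aluminium hydride gives the allylic alcohol with both alkene geometries and the carbon–iodine bond unchanged.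

Step 24
Reactants: 43 (2Z,4R,6E)-2-ethyl-7-iodo-4-methylhepta-2,6-dien-1-ol
Product: 44 (2Z,4R,6E)-2-ethyl-7-iodo-4-methylhepta-2,6-dienal
Conditions: MnO2, CH2Cl2, rt
Reagents that add atoms: none
Why: Heterogeneous, neutral MnO2 oxidation is selective for allylic alcohols and should preserve the Z geometry of the enal, which is used at once.

Step 25
Reactants: 44 (2Z,4R,6E)-2-ethyl-7-iodo-4-methylhepta-2,6-dienal; 45 diethyl {2-[methoxy(methyl)amino]-2-oxoethyl}phosphonate
Product: 47 (2E,4Z,6R,8E)-4-ethyl-9-iodo-N-methoxy-N,6-dimethylnona-2,4,8-trienamide, via sodium phosphonate 46 (not isolated)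
Conditions: 45, NaH, THF, 0 °C; then 44, 0 °C to rt
Reagents that add atoms: none
Why: Horner–Wadsworth–Emmons olefination with a stabilised amide phosphonate is fast at low temperature and E-selective, so C6=C7 forms before the Z enal can isomerise.

Step 26
Reactants: 47 (2E,4Z,6R,8E)-4-ethyl-9-iodo-N-methoxy-N,6-dimethylnona-2,4,8-trienamide
Product: 48 (2E,4Z,6R,8E)-4-ethyl-9-iodo-6-methylnona-2,4,8-trienal
Conditions: iBu2AlH, THF, −78 °C
Reagents that add atoms: none
Why: Reduction of a Weinreb amide stops at the chelated tetrahedral intermediate, which releases the aldehyde only on work-up.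

Step 27
Reactants: 48 (2E,4Z,6R,8E)-4-ethyl-9-iodo-6-methylnona-2,4,8-trienal; 49 trans-2-butene
Product: 54 (3S,4R,5E,7Z,9R,11E)-7-ethyl-12-iodo-3,9-dimethyldodeca-1,5,7,11-tetraen-4-ol, via crotylpotassium 50 (not isolated), via potassium borate 51 (not isolated), via crotylborane 52 (not isolated), via borinate 53 (not isolated)
Conditions: 49, n-BuLi, KOtBu, THF, −78 to −45 °C; (−)-Ipc2BOMe, −78 °C; BF3·OEt2; then 48, −78 °C; NaOH, H2O2, 0 °C to rt
Reagents that add atoms: none
Why: Brown crotylboration proceeds through a chair transition state, so the E crotyl group gives the anti C4/C5 pair, and the isopinocampheyl groups derived from (+)-α-pinene direct attack to the Si face of the aldehyde, giving (4S,5R).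

Step 28
Reactants: 54 (3S,4R,5E,7Z,9R,11E)-7-ethyl-12-iodo-3,9-dimethyldodeca-1,5,7,11-tetraen-4-ol; 55 acryloyl chloride
Product: 56 (3S,4R,5E,7Z,9R,11E)-7-ethyl-12-iodo-3,9-dimethyldodeca-1,5,7,11-tetraen-4-yl prop-2-enoate
Conditions: 55, iPr2NEt, DMAP (cat.), CH2Cl2, 0 °C
Reagents that add atoms: none
Why: O-Acylation of a secondary alcohol under mild basic conditions brings in C1 and C2 without touching C5.

Step 29
Reactants: 56 (3S,4R,5E,7Z,9R,11E)-7-ethyl-12-iodo-3,9-dimethyldodeca-1,5,7,11-tetraen-4-yl prop-2-enoate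
Product: 57 (5S,6R)-6-[(1E,3Z,5R,7E)-3-ethyl-8-iodo-5-methylocta-1,3,7-trien-1-yl]-5-methyl-5,6-dihydro-2H-pyran-2-one
Conditions: second-generation Grubbs catalyst (H2IMes)(PCy3)Cl2Ru=CHPh (5 mol %), CH2Cl2 (high dilution), reflux
Reagents that add atoms: none
Why: Ring-closing metathesis starts at the only monosubstituted electron-rich alkene and closes onto the acrylate to the six-membered lactone, while the internal diene and the alkenyl iodide are much less reactive.

Step 30
Reactants: 32 (2S,3R,4R,5E)-2-[(2R,3R,5R)-5-(2-hydroxyethyl)-3,5-dimethyltetrahydrofuran-2-yl]-4-methyl-6-(tributylstannyl)hept-5-en-3-ol; 57 (5S,6R)-6-[(1E,3Z,5R,7E)-3-ethyl-8-iodo-5-methylocta-1,3,7-trien-1-yl]-5-methyl-5,6-dihydro-2H-pyran-2-one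
Product: 58 (17R)-C17,C24-diol of the target
Conditions: Pd2(dba)3 (5 mol %), AsPh3 (20 mol %), DMF, rt to 40 °C, dark
Reagents that add atoms: none
Why: Stille coupling joins C13 and C14 with retention at both alkenyl partners under neutral conditions that tolerate the free hydroxyl groups and the lactone.

Step 31
Reactants: 58 (17R)-C17,C24-diol of the target
Product: 59 target CNP0166598.2
Conditions: Dess–Martin periodinane (excess), NaHCO3, CH2Cl2, 0 °C to rt
Reagents that add atoms: none
Why: Buffered Dess–Martin oxidation converts the secondary C17 and the primary C24 carbinol in one operation without acid or base strong enough to epimerise C16 or C18, to move the C14=C15 alkene or to open the β-alkoxy aldehyde.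

Compound list
1 | (S)-3-bromo-2-methylpropan-1-ol | OC[C@H](C)CBr | starting material
2 | (S)-(3-bromo-2-methylpropoxy)(tert-butyl)dimethylsilane | CC(C)(C)[Si](C)(C)OC[C@H](C)CBr | intermediate
3 | lithium acetylide–ethylenediamine complex | [Li+].[C-]#C.NCCN | starting material
4 | (R)-tert-butyldimethyl[(2-methylpent-4-yn-1-yl)oxy]silane | CC(C)(C)[Si](C)(C)OC[C@H](C)CC#C | intermediate
5 | trimethylaluminium | C[Al](C)C | starting material
6 | paraformaldehyde (reacts as formaldehyde) | C=O | starting material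
7 | (E)-alkenyldimethylalane from syn methylalumination of 4 | CC(C)(C)[Si](C)(C)OC[C@H](C)C/C(C)=C/[Al](C)C | intermediate
8 | lithium butyl(alkenyl)dimethylalanate from 7 | CC(C)(C)[Si](C)(C)OC[C@H](C)C/C(C)=C/[Al-](C)(C)CCCC.[Li+] | intermediate
9 | (R,E)-6-[(tert-butyldimethylsilyl)oxy]-3,5-dimethylhex-2-en-1-ol | CC(C)(C)[Si](C)(C)OC[C@H](C)C/C(C)=C/CO | intermediate
10 | {(2R,3R)-3-[(R)-3-((tert-butyldimethylsilyl)oxy)-2-methylpropyl]-3-methyloxiran-2-yl}methanol | CC(C)(C)[Si](C)(C)OC[C@H](C)C[C@@]1(C)O[C@@H]1CO | intermediate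
11 | (3R,5R)-6-[(tert-butyldimethylsilyl)oxy]-3,5-dimethylhexane-1,3-diol | CC(C)(C)[Si](C)(C)OC[C@H](C)C[C@@](C)(O)CCO | intermediate
12 | (3R,5R)-6-[(tert-butyldimethylsilyl)oxy]-1-[(tert-butyldiphenylsilyl)oxy]-3,5-dimethylhexan-3-ol | CC(C)(C)[Si](C)(C)OC[C@H](C)C[C@@](C)(O)CCO[Si](c1ccccc1)(c1ccccc1)C(C)(C)C | intermediate
13 | (2R,4R)-6-[(tert-butyldiphenylsilyl)oxy]-2,4-dimethylhexane-1,4-diol | OC[C@H](C)C[C@@](C)(O)CCO[Si](c1ccccc1)(c1ccccc1)C(C)(C)C | intermediate
14 | (2R,4R)-6-[(tert-butyldiphenylsilyl)oxy]-4-hydroxy-2,4-dimethylhexanal | O=C[C@H](C)C[C@@](C)(O)CCO[Si](c1ccccc1)(c1ccccc1)C(C)(C)C | intermediate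
15 | (3R,5R)-5-{2-[(tert-butyldiphenylsilyl)oxy]ethyl}-3,5-dimethyltetrahydrofuran-2-ol, both anomers | OC1O[C@@](C)(CCO[Si](c2ccccc2)(c2ccccc2)C(C)(C)C)C[C@H]1C | intermediate
16 | ethyltriphenylphosphonium bromide | CC[P+](c1ccccc1)(c1ccccc1)c1ccccc1.[Br-] | starting material
17 | ethylidenetriphenylphosphorane | CC=P(c1ccccc1)(c1ccccc1)c1ccccc1 | intermediate
18 | (3R,5R,6Z)-1-[(tert-butyldiphenylsilyl)oxy]-3,5-dimethyloct-6-en-3-ol (key-step precursor, C18–C24) | C/C=C\[C@H](C)C[C@@](C)(O)CCO[Si](c1ccccc1)(c1ccccc1)C(C)(C)C | intermediate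
19 | carbon monoxide | [C-]#[O+] | starting material
20 | methanol | CO | starting material
21 | σ-alkylpalladium chloride, Pd on C18 anti to the new O–C19 bond (other ligands omitted) | Cl[Pd][C@H](C)[C@@H]1O[C@@](C)(CCO[Si](c2ccccc2)(c2ccccc2)C(C)(C)C)C[C@H]1C | intermediate
22 | acylpalladium chloride after CO insertion with retention at C18 (other ligands omitted) | Cl[Pd]C(=O)[C@H](C)[C@@H]1O[C@@](C)(CCO[Si](c2ccccc2)(c2ccccc2)C(C)(C)C)C[C@H]1C | intermediate
23 | methyl (R)-2-[(2R,3R,5R)-5-{2-[(tert-butyldiphenylsilyl)oxy]ethyl}-3,5-dimethyltetrahydrofuran-2-yl]propanoate (C17–C24) | COC(=O)[C@H](C)[C@@H]1O[C@@](C)(CCO[Si](c2ccccc2)(c2ccccc2)C(C)(C)C)C[C@H]1C | intermediate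
24 | (S)-2-[(2R,3R,5R)-5-{2-[(tert-butyldiphenylsilyl)oxy]ethyl}-3,5-dimethyltetrahydrofuran-2-yl]propan-1-ol | OC[C@H](C)[C@@H]1O[C@@](C)(CCO[Si](c2ccccc2)(c2ccccc2)C(C)(C)C)C[C@H]1C | intermediate
25 | (R)-2-[(2R,3R,5R)-5-{2-[(tert-butyldiphenylsilyl)oxy]ethyl}-3,5-dimethyltetrahydrofuran-2-yl]propanal | O=C[C@H](C)[C@@H]1O[C@@](C)(CCO[Si](c2ccccc2)(c2ccccc2)C(C)(C)C)C[C@H]1C | intermediate
26 | pent-3-yn-2-one | CC#CC(C)=O | starting material
27 | (S)-pent-3-yn-2-ol | CC#C[C@H](C)O | intermediate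
28 | (S)-pent-3-yn-2-yl methanesulfonate | CC#C[C@H](C)OS(C)(=O)=O | intermediate
29 | (aR)-ethyl(penta-2,3-dien-2-yl)zinc | CC[Zn]C(C)=[C@]=C([H])C | intermediate
30 | (2S,3R,4R)-2-[(2R,3R,5R)-5-{2-[(tert-butyldiphenylsilyl)oxy]ethyl}-3,5-dimethyltetrahydrofuran-2-yl]-4-methylhept-5-yn-3-ol | CC#C[C@@H](C)[C@@H](O)[C@H](C)[C@@H]1O[C@@](C)(CCO[Si](c2ccccc2)(c2ccccc2)C(C)(C)C)C[C@H]1C | intermediate
31 | (2S,3R,4R)-2-[(2R,3R,5R)-5-(2-hydroxyethyl)-3,5-dimethyltetrahydrofuran-2-yl]-4-methylhept-5-yn-3-ol | CC#C[C@@H](C)[C@@H](O)[C@H](C)[C@@H]1O[C@@](C)(CCO)C[C@H]1C | intermediate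
32 | (2S,3R,4R,5E)-2-[(2R,3R,5R)-5-(2-hydroxyethyl)-3,5-dimethyltetrahydrofuran-2-yl]-4-methyl-6-(tributylstannyl)hept-5-en-3-ol (C14–C24) | CCCC[Sn](CCCC)(CCCC)/C(C)=C/[C@@H](C)[C@@H](O)[C@H](C)[C@@H]1O[C@@](C)(CCO)C[C@H]1C | intermediate
33 | (E)-alkenylzirconocene chloride from 4 (cyclopentadienyl rings written as σ-bonded C5H5) | CC(C)(C)[Si](C)(C)OC[C@H](C)C/C=C/[Zr](Cl)(C1C=CC=C1)C1C=CC=C1 | intermediate
34 | (R,E)-tert-butyl[(5-iodo-2-methylpent-4-en-1-yl)oxy]dimethylsilane | CC(C)(C)[Si](C)(C)OC[C@H](C)C/C=C/I | intermediate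
35 | (R,E)-5-iodo-2-methylpent-4-en-1-ol | OC[C@H](C)C/C=C/I | intermediate
36 | (R,E)-5-iodo-2-methylpent-4-enal | O=C[C@H](C)C/C=C/I | intermediate
37 | methyl bis(2,2,2-trifluoroethyl)phosphonoacetate | COC(=O)CP(=O)(OCC(F)(F)F)OCC(F)(F)F | starting material
38 | iodoethane | CCI | starting material
39 | sodium salt of 37 | [Na+].COC(=O)[CH-]P(=O)(OCC(F)(F)F)OCC(F)(F)F | intermediate
40 | methyl 2-[bis(2,2,2-trifluoroethoxy)phosphoryl]butanoate (racemic) | CCC(C(=O)OC)P(=O)(OCC(F)(F)F)OCC(F)(F)F | intermediate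
41 | potassium salt of 40 | [K+].CC[C-](C(=O)OC)P(=O)(OCC(F)(F)F)OCC(F)(F)F | intermediate
42 | methyl (2Z,4R,6E)-2-ethyl-7-iodo-4-methylhepta-2,6-dienoate | CCC(=C/[C@H](C)C/C=C/I)/C(=O)OC | intermediate
43 | (2Z,4R,6E)-2-ethyl-7-iodo-4-methylhepta-2,6-dien-1-ol | CCC(=C/[C@H](C)C/C=C/I)/CO | intermediate
44 | (2Z,4R,6E)-2-ethyl-7-iodo-4-methylhepta-2,6-dienal | CCC(=C/[C@H](C)C/C=C/I)/C=O | intermediate
45 | diethyl {2-[methoxy(methyl)amino]-2-oxoethyl}phosphonate | CCOP(=O)(CC(=O)N(C)OC)OCC | starting material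
46 | sodium salt of 45 | [Na+].CCOP(=O)(OCC)[CH-]C(=O)N(C)OC | intermediate
47 | (2E,4Z,6R,8E)-4-ethyl-9-iodo-N-methoxy-N,6-dimethylnona-2,4,8-trienamide | CCC(=C/[C@H](C)C/C=C/I)/C=C/C(=O)N(C)OC | intermediate
48 | (2E,4Z,6R,8E)-4-ethyl-9-iodo-6-methylnona-2,4,8-trienal | CCC(=C/[C@H](C)C/C=C/I)/C=C/C=O | intermediate
49 | trans-2-butene | C/C=C/C | starting material
50 | (E)-crotylpotassium | C/C=C/[CH2-].[K+] | intermediate
51 | potassium (E)-crotyl(methoxy)diisopinocampheylborate | C/C=C/C[B-](OC)([C@@H]1C[C@@H]2C[C@@H](C2(C)C)[C@H]1C)[C@@H]1C[C@@H]2C[C@@H](C2(C)C)[C@H]1C.[K+] | intermediate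
52 | (E)-crotyldiisopinocampheylborane, Ipc groups from (+)-α-pinene | C/C=C/CB([C@@H]1C[C@@H]2C[C@@H](C2(C)C)[C@H]1C)[C@@H]1C[C@@H]2C[C@@H](C2(C)C)[C@H]1C | intermediate
53 | diisopinocampheylborinate of 54 | CCC(=C/[C@H](C)C/C=C/I)/C=C/[C@@H](OB([C@@H]1C[C@@H]2C[C@@H](C2(C)C)[C@H]1C)[C@@H]1C[C@@H]2C[C@@H](C2(C)C)[C@H]1C)[C@@H](C)C=C | intermediate
54 | (3S,4R,5E,7Z,9R,11E)-7-ethyl-12-iodo-3,9-dimethyldodeca-1,5,7,11-tetraen-4-ol | CCC(=C/[C@H](C)C/C=C/I)/C=C/[C@@H](O)[C@@H](C)C=C | intermediate
55 | acryloyl chloride | C=CC(=O)Cl | starting material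
56 | (3S,4R,5E,7Z,9R,11E)-7-ethyl-12-iodo-3,9-dimethyldodeca-1,5,7,11-tetraen-4-yl prop-2-enoate | CCC(=C/[C@H](C)C/C=C/I)/C=C/[C@@H](OC(=O)C=C)[C@@H](C)C=C | intermediate
57 | (5S,6R)-6-[(1E,3Z,5R,7E)-3-ethyl-8-iodo-5-methylocta-1,3,7-trien-1-yl]-5-methyl-5,6-dihydro-2H-pyran-2-one (C1–C13) | CCC(=C/[C@H](C)C/C=C/I)/C=C/[C@H]1OC(=O)C=C[C@@H]1C | intermediate
58 | (5S,6R)-6-{(1E,3Z,5R,7E,9E,11R,12R,13S)-3-ethyl-12-hydroxy-13-[(2R,3R,5R)-5-(2-hydroxyethyl)-3,5-dimethyltetrahydrofuran-2-yl]-5,9,11-trimethyltetradeca-1,3,7,9-tetraen-1-yl}-5-methyl-5,6-dihydro-2H-pyran-2-one | CCC(=C/[C@H](C)C/C=C/C(C)=C/[C@@H](C)[C@@H](O)[C@H](C)[C@@H]1O[C@@](C)(CCO)C[C@H]1C)/C=C/[C@H]1OC(=O)C=C[C@@H]1C | intermediate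
59 | target CNP0166598.2, (4S,5R,10R,16R,18R,19R,20R,22R; 6E,8Z,12E,14E) C17 ketone and C24 aldehyde | CCC(=C/[C@H](C)C/C=C/C(C)=C/[C@@H](C)C(=O)[C@H](C)[C@@H]1O[C@@](C)(CC=O)C[C@H]1C)/C=C/[C@H]1OC(=O)C=C[C@@H]1C | target

Total step count: 31.
Longest linear sequence: 17 steps (steps 1–12, 15–17, 30 and 31). The lactone branch runs over 15 steps (1, 2, 18–20, 22–31).

Steps most likely to fail

1. Step 10.
- **What may go wrong:** capture of the secondary alkylpalladium by CO may lose to β-hydride elimination, or the two alkene faces may not be differentiated well enough.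
- **Fallback:** it sets out from lactol 15 and returns at ester 23, and it forms the C18–C19 bond on a preformed ring, so no alkylpalladium is involved. Acetylation (Ac2O, pyridine, DMAP) gives the lactol acetate F1. Commercial (S)-4-isopropyl-1,3-thiazolidine-2-thione is acylated with propanoyl chloride (Et3N, CH2Cl2) to the N-propanoyl thiazolidinethione F2. TiCl4 and iPr2NEt convert it at −78 °C into the chelated Z chlorotitanium enolate F3. Addition of F1 and SnCl4 generates the five-membered oxocarbenium ion. The enolate should attack it trans to the C20 methyl group while the auxiliary fixes C18, giving the anti α-methyl-β-alkoxy imide F4. Methanolysis (MeOH, DMAP) releases the auxiliary and gives 23.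

2. Step 17.
- **What may go wrong:** part of the tin may be delivered to C15 (poor regioselectivity), and protodestannylation may occur on purification.
- **Fallback:** it sets out from alkyne 31 and iodide 57 and returns at diol 58 with the polarity of the coupling reversed. Excess Cp2ZrHCl (THF, 40 °C) metalates both hydroxyl groups and hydrozirconates the alkyne. Reversible addition moves the metal to the less hindered C14, giving the alkenylzirconocene F5, and I2 converts it into the E alkenyl iodide F6. Iodide 57 is stannylated with Me3SnSnMe3 and Pd(PPh3)4 to the alkenylstannane F7. Stille coupling of F6 and F7 under the conditions of step 30 gives 58.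

3. Step 31.
- **What may go wrong:** oxidation of the hindered C17 carbinol may be slow. During that time epimerisation at C16 or C18, migration of the C14=C15 alkene into conjugation, or β-elimination next to the new aldehyde could set in on the most valuable intermediate.
- **Fallback:** it sets out from stannane 32 and returns at target 59 by changing the order of events. Buffered Dess–Martin oxidation is carried out on the small fragment and gives the keto aldehyde stannane F8, whose integrity can be checked. It is then joined to 57 under the neutral conditions of step 30, so the coupling becomes the last step.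

Further compounds
F1 | step 10 | (3R,5R)-5-{2-[(tert-butyldiphenylsilyl)oxy]ethyl}-3,5-dimethyltetrahydrofuran-2-yl acetate, both anomers | CC(=O)OC1O[C@@](C)(CCO[Si](c2ccccc2)(c2ccccc2)C(C)(C)C)C[C@H]1C
F2 | step 10 | (S)-4-isopropyl-3-propanoyl-1,3-thiazolidine-2-thione | CC(C)[C@H]1CSC(=S)N1C(=O)CC
F3 | step 10 | Z chlorotitanium enolate of F2 | C/C=C(\O[Ti](Cl)(Cl)Cl)N1C(=S)SC[C@@H]1C(C)C
F4 | step 10 | (R)-2-[(2R,3R,5R)-5-{2-[(tert-butyldiphenylsilyl)oxy]ethyl}-3,5-dimethyltetrahydrofuran-2-yl]-1-[(S)-4-isopropyl-2-thioxo-1,3-thiazolidin-3-yl]propan-1-one | CC(C)[C@H]1CSC(=S)N1C(=O)[C@H](C)[C@@H]2O[C@@](C)(CCO[Si](c3ccccc3)(c3ccccc3)C(C)(C)C)C[C@H]2C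
F5 | step 17 | C14 alkenylzirconocene chloride of 31 with both oxygens zirconated (cyclopentadienyl rings written as σ-bonded C5H5) | Cl[Zr](C1C=CC=C1)(C1C=CC=C1)/C(C)=C/[C@@H](C)[C@@H](O[Zr](Cl)(C1C=CC=C1)C1C=CC=C1)[C@H](C)[C@@H]1O[C@@](C)(CCO[Zr](Cl)(C2C=CC=C2)C2C=CC=C2)C[C@H]1C
F6 | step 17 | (2S,3R,4R,5E)-2-[(2R,3R,5R)-5-(2-hydroxyethyl)-3,5-dimethyltetrahydrofuran-2-yl]-6-iodo-4-methylhept-5-en-3-ol | I/C(C)=C/[C@@H](C)[C@@H](O)[C@H](C)[C@@H]1O[C@@](C)(CCO)C[C@H]1C
F7 | step 17 | (5S,6R)-6-[(1E,3Z,5R,7E)-3-ethyl-5-methyl-8-(trimethylstannyl)octa-1,3,7-trien-1-yl]-5-methyl-5,6-dihydro-2H-pyran-2-one | CCC(=C/[C@H](C)C/C=C/[Sn](C)(C)C)/C=C/[C@H]1OC(=O)C=C[C@@H]1C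
F8 | step 31 | C14 tributylstannane of the C14–C24 keto aldehyde | CCCC[Sn](CCCC)(CCCC)/C(C)=C/[C@@H](C)C(=O)[C@H](C)[C@@H]1O[C@@](C)(CC=O)C[C@H]1C
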